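Ring A of the chromene (C4a, C5–C8, C8a) is built from a four-carbon cyclobutenone and a two-carbon ynol ether. The feature exploited is that, of the three alternating ring A oxygens, only the one on C8a, flanked by the C8 prenyl group and C4a, is the pyran oxygen O1. Benzannulation of racemic 3-ethoxy-4-prenylcyclobut-2-en-1-one with ethoxyacetylene forms C8a–C4a, C5–C6 and C8a–C8 in one operation. It delivers the prenylated ring with C8a–OH as the only free phenol and C5–O and C7–O as ethyl ethers. Chromene annulation at O1/C4a, aroylation at C6 and deprotection then finish.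

Key step: step 3

Assumption: the two non-pyran oxygens are carried as ethyl ethers because ethoxyacetylene is the readily purchased terminal ynol ether; the target is achiral, and compounds 5, 7, 9, 13 and 20 are racemic with stereocenters that do not survive.

Step 1
Reactants: 1 5-methylhex-4-enoic acid
Product: 2 5-methylhex-4-enoyl chloride
Conditions: (COCl)2, DMF (cat.), CH2Cl2, 0 °C → rt
Reagents that add atoms: oxalyl chloride, O=C(Cl)C(Cl)=O
Why: Standard acid chloride formation through the DMF-derived chloroiminium catalyst; the low temperature and volatile by-products should leave the trisubstituted alkene untouched, and 2 is used crude.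

Step 2
Reactants: 2 5-methylhex-4-enoyl chloride; 3 ethoxyacetylene
Product: 5 3-ethoxy-4-(3-methylbut-2-en-1-yl)cyclobut-2-en-1-one (racemic), via prenylketene 4 (not isolated)
Conditions: 3 (3 equiv), Et3N, Et2O, rt, 2 added over 4 h
Reagents that add atoms: none
Why: Dehydrochlorination gives monoalkylketene 4 at low concentration, which excess ynol ether intercepts in a thermal ketene–alkyne (2+2) cycloaddition; the nucleophilic terminal carbon of 3 bonds to the ketene carbonyl carbon, so ethoxy ends on C3 and prenyl on C4, and the racemic C4 center is erased in step 3.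

Step 3
Reactants: 5 3-ethoxy-4-(3-methylbut-2-en-1-yl)cyclobut-2-en-1-one; 3 ethoxyacetylene
Product: 10 3,5-diethoxy-2-(3-methylbut-2-en-1-yl)phenol, via vinylketene 6 (not isolated), via vinylcyclobutenone 7 (not isolated), via dienylketene 8 (not isolated), via cyclohexadienone 9 (not isolated)
Conditions: 3 (4 equiv), toluene, sealed tube, 90 °C; then KOH, MeOH, rt
Reagents that add atoms: none
Why: Heating opens 5 by conrotatory 4π cleavage of C1–C4 (prenyl rotating outward) to vinylketene 6, the terminal CH carbon of 3 adds to the ketene carbon in a (2+2) cycloaddition giving 7, and reversible 4π opening of 7 to dienylketene 8, 6π electrocyclization to 9 and enolization should give phenol 10. The closest known reaction is the Danheiser benzannulation of cyclobutenones with alkoxyacetylenes, whose own intermediate 7 is a 3-alkoxycyclobutenone that opens under the same conditions, which supports the opening of the vinylogous ester 5. Ring A is closed by the thermal disrotatory 6π electrocyclization of 8, which joins the ketene carbon (C8a) to the prenyl-bearing terminus (C8) and so re-makes the bond that opened first, after the (2+2) event has made C8a–C4a and C5–C6. No stereocenter survives, since the racemic centers of 5, 7 and 9 all become aromatic carbons. The one selectivity needed is the orientation of the (2+2) addition, and the polarized ynol ether secures it: its unsubstituted nucleophilic carbon bonds to the electrophilic ketene carbon and its oxygen-bearing carbon to the ketene α-carbon, so the oxygens fall 1,3,5 and the C8a hydroxyl, between C8-prenyl and C4a–H, is the only free one. Excess 3 keeps 6 from being trapped by the product, and the methanolic KOH treatment returns any aryl ester formed in that way to 10.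

Step 4
Reactants: 10 3,5-diethoxy-2-(3-methylbut-2-en-1-yl)phenol; 11 3-chloro-3-methylbut-1-yne
Product: 12 1,5-diethoxy-2-(3-methylbut-2-en-1-yl)-3-[(2-methylbut-3-yn-2-yl)oxy]benzene
Conditions: DBU, CuCl2·2H2O (cat.), MeCN, 0 °C → rt
Reagents that add atoms: none
Why: Copper-catalysed O-alkylation of a phenol with a tertiary propargylic chloride (Godfrey-type conditions) proceeds through a copper acetylide-derived electrophile and should etherify even this ortho-substituted phenol at 0 °C without touching the ethers or the prenyl group.

Step 5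
Reactants: 12 1,5-diethoxy-2-(3-methylbut-2-en-1-yl)-3-[(2-methylbut-3-yn-2-yl)oxy]benzene
Product: 16 5,7-diethoxy-2,2-dimethyl-8-(3-methylbut-2-en-1-yl)-2H-chromene, via allenyl dienone 13 (not isolated), via allenylphenol 14 (not isolated), via quinone methide 15 (not isolated)
Conditions: o-xylene, 140 °C
Reagents that add atoms: none
Why: Aryl propargyl ether Claisen rearrangement to C4a, the only free ortho carbon (C8 carries the prenyl group), followed by enolization, 1,5-hydrogen shift and oxa-6π electrocyclization, should close the 2,2-dimethyl-2H-pyran ring with no stereocenter formed and no free phenol left beside the prenyl group.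

Step 6
Reactants: 17 4-hydroxybenzaldehyde
Product: 18 4-(triisopropylsilyloxy)benzaldehyde
Conditions: TIPSCl, imidazole, DMF, rt
Reagents that add atoms: chlorotriisopropylsilane, CC(C)[Si](Cl)(C(C)C)C(C)C
Why: Routine phenol silylation; the triisopropylsilyl ether is chosen because it should tolerate the aryllithium addition of step 7 and the boron Lewis acid of step 9 better than smaller silyl groups.

Step 7
Reactants: 16 5,7-diethoxy-2,2-dimethyl-8-(3-methylbut-2-en-1-yl)-2H-chromene; 18 4-(triisopropylsilyloxy)benzaldehyde
Product: 20 [5,7-diethoxy-2,2-dimethyl-8-(3-methylbut-2-en-1-yl)-2H-chromen-6-yl][4-(triisopropylsilyloxy)phenyl]methanol (racemic), via aryllithium 19 (not isolated)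
Conditions: n-BuLi, THF, 0 °C → rt; then 18, −78 → 0 °C; H2O
Reagents that add atoms: none
Why: Directed ortho-metalation at C6, the only aromatic C–H of ring A and the site flanked by both ethoxy groups, followed by 1,2-addition of aryllithium 19 to the aldehyde; the carbinol center forms racemic and is removed in step 8.

Step 8
Reactants: 20 [5,7-diethoxy-2,2-dimethyl-8-(3-methylbut-2-en-1-yl)-2H-chromen-6-yl][4-(triisopropylsilyloxy)phenyl]methanol
Product: 21 [5,7-diethoxy-2,2-dimethyl-8-(3-methylbut-2-en-1-yl)-2H-chromen-6-yl][4-(triisopropylsilyloxy)phenyl]methanone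
Conditions: Dess–Martin periodinane, NaHCO3, CH2Cl2, 0 °C → rt
Reagents that add atoms: none
Why: Dess–Martin oxidation of a hindered doubly benzylic secondary alcohol to the diaryl ketone under buffered, non-acidic conditions that should not affect the prenyl and chromene alkenes or the silyl ether.

Step 9
Reactants: 21 [5,7-diethoxy-2,2-dimethyl-8-(3-methylbut-2-en-1-yl)-2H-chromen-6-yl][4-(triisopropylsilyloxy)phenyl]methanone
Product: 22 [5,7-dihydroxy-2,2-dimethyl-8-(3-methylbut-2-en-1-yl)-2H-chromen-6-yl][4-(triisopropylsilyloxy)phenyl]methanone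
Conditions: BCl3, n-Bu4NI, CH2Cl2, −78 → 0 °C; aq. NaHCO3
Reagents that add atoms: none
Why: BCl3 binds the ketone oxygen together with an ortho ethoxy oxygen and iodide removes the ethyl group by SN2 attack to leave a six-membered boron chelate, and the same BCl3/iodide pair, a known reagent for primary alkyl aryl ethers below room temperature, should remove the second ethoxy group; no protic acid is present before the bicarbonate quench, which should spare the prenyl group, the chromene and the hindered silyl ether.

Step 10
Reactants: 22 [5,7-dihydroxy-2,2-dimethyl-8-(3-methylbut-2-en-1-yl)-2H-chromen-6-yl][4-(triisopropylsilyloxy)phenyl]methanone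
Product: 23 Vismiaphenone E, [5,7-dihydroxy-2,2-dimethyl-8-(3-methylbut-2-en-1-yl)-2H-chromen-6-yl](4-hydroxyphenyl)methanone
Conditions: TBAF, AcOH, THF, 0 °C
Reagents that add atoms: none
Why: Fluoride cleavage of the aryl silyl ether, fast because the 4-acylphenoxide is a good leaving group, with acetic acid buffering so that the triphenol is not exposed to strong base.

Compound list
1 | 5-methylhex-4-enoic acid | CC(C)=CCCC(=O)O | starting material
2 | 5-methylhex-4-enoyl chloride | CC(C)=CCCC(=O)Cl | intermediate
3 | ethoxyacetylene (ethoxyethyne) | C#COCC | starting material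
4 | prenylketene, 5-methylhexa-1,4-dien-1-one | O=C=CCC=C(C)C | intermediate (not isolated)
5 | 3-ethoxy-4-(3-methylbut-2-en-1-yl)cyclobut-2-en-1-one, racemic | CCOC1=CC(=O)C1CC=C(C)C | intermediate
6 | vinylketene, (3Z)-3-ethoxy-7-methylocta-1,3,6-trien-1-one | O=C=C/C(OCC)=C/CC=C(C)C | intermediate (not isolated)
7 | vinylcyclobutenone, 3-ethoxy-4-[(1Z)-1-ethoxy-5-methylhexa-1,4-dien-1-yl]cyclobut-2-en-1-one, racemic | O=C1C=C(OCC)C1/C(OCC)=C/CC=C(C)C | intermediate (not isolated)
8 | dienylketene, (3E,5Z)-3,5-diethoxy-9-methyldeca-1,3,5,8-tetraen-1-one | O=C=C/C(OCC)=C\C(OCC)=C\CC=C(C)C | intermediate (not isolated)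
9 | cyclohexadienone, 3,5-diethoxy-6-(3-methylbut-2-en-1-yl)cyclohexa-2,4-dien-1-one, racemic | O=C1C=C(OCC)C=C(OCC)C1CC=C(C)C | intermediate (not isolated)
10 | 3,5-diethoxy-2-(3-methylbut-2-en-1-yl)phenol | Oc1cc(OCC)cc(OCC)c1CC=C(C)C | intermediate
11 | 3-chloro-3-methylbut-1-yne | C#CC(C)(C)Cl | starting material
12 | 1,5-diethoxy-2-(3-methylbut-2-en-1-yl)-3-[(2-methylbut-3-yn-2-yl)oxy]benzene | C#CC(C)(C)Oc1cc(OCC)cc(OCC)c1CC=C(C)C | intermediate
13 | allenyl dienone, 3,5-diethoxy-6-(3-methylbuta-1,2-dien-1-yl)-2-(3-methylbut-2-en-1-yl)cyclohexa-2,4-dien-1-one, racemic | O=C1C(CC=C(C)C)=C(OCC)C=C(OCC)C1C=C=C(C)C | intermediate (not isolated)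
14 | allenylphenol, 3,5-diethoxy-2-(3-methylbuta-1,2-dien-1-yl)-6-(3-methylbut-2-en-1-yl)phenol | Oc1c(CC=C(C)C)c(OCC)cc(OCC)c1C=C=C(C)C | intermediate (not isolated)
15 | quinone methide, (6Z)-3,5-diethoxy-2-(3-methylbut-2-en-1-yl)-6-(3-methylbut-2-en-1-ylidene)cyclohexa-2,4-dien-1-one | CC(C)=C/C=C1\C(=O)C(CC=C(C)C)=C(OCC)C=C1OCC | intermediate (not isolated)
16 | 5,7-diethoxy-2,2-dimethyl-8-(3-methylbut-2-en-1-yl)-2H-chromene | CCOc1cc(OCC)c2C=CC(C)(C)Oc2c1CC=C(C)C | intermediate
17 | 4-hydroxybenzaldehyde | O=Cc1ccc(O)cc1 | starting material
18 | 4-(triisopropylsilyloxy)benzaldehyde | CC(C)[Si](Oc1ccc(C=O)cc1)(C(C)C)C(C)C | intermediate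
19 | aryllithium, [5,7-diethoxy-2,2-dimethyl-8-(3-methylbut-2-en-1-yl)-2H-chromen-6-yl]lithium | [Li]c1c(OCC)c2C=CC(C)(C)Oc2c(CC=C(C)C)c1OCC | intermediate (not isolated)
20 | [5,7-diethoxy-2,2-dimethyl-8-(3-methylbut-2-en-1-yl)-2H-chromen-6-yl][4-(triisopropylsilyloxy)phenyl]methanol, racemic | CCOc1c(C(O)c2ccc(O[Si](C(C)C)(C(C)C)C(C)C)cc2)c(OCC)c2C=CC(C)(C)Oc2c1CC=C(C)C | intermediate
21 | [5,7-diethoxy-2,2-dimethyl-8-(3-methylbut-2-en-1-yl)-2H-chromen-6-yl][4-(triisopropylsilyloxy)phenyl]methanone | CCOc1c(C(=O)c2ccc(O[Si](C(C)C)(C(C)C)C(C)C)cc2)c(OCC)c2C=CC(C)(C)Oc2c1CC=C(C)C | intermediate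
22 | [5,7-dihydroxy-2,2-dimethyl-8-(3-methylbut-2-en-1-yl)-2H-chromen-6-yl][4-(triisopropylsilyloxy)phenyl]methanone | CC(C)=CCc1c(O)c(C(=O)c2ccc(O[Si](C(C)C)(C(C)C)C(C)C)cc2)c(O)c2c1OC(C)(C)C=C2 | intermediate
23 | Vismiaphenone E | CC(C)=CCc1c(O)c(C(=O)c2ccc(O)cc2)c(O)c2c1OC(C)(C)C=C2 | target

Total step count: 10. Longest linear sequence: 9 steps (steps 1–5 and 7–10); step 6 is a one-step side branch.

Steps most likely to fail

Step 3. The vinylogous-ester cyclobutenone may open only sluggishly at temperatures where the volatile alkyne begins to fragment to ketene and ethylene. The vinylketene may also be intercepted by the phenol already formed, or isomerize by hydrogen shift if the prenyl group rotates inward. The fallback sets out from ethoxyacetylene 3 and comes back at phenol 10. Deprotonation of 3 with n-BuLi (THF, −78 °C) gives lithium ethoxyacetylide F1, which is alkylated with prenyl bromide (DMPU, −78 °C → rt) to 1-ethoxy-5-methylhex-4-en-1-yne F2. Heating F2 with purchased 3-ethoxycyclobut-2-en-1-one (CCOC1=CC(=O)C1) in toluene at 100 °C runs the benzannulation with the roles exchanged. The prenyl group now arrives on the nucleophilic alkyne carbon that bonds to the ketene carbon, so C8a–C8, C6–C7 and C8a–C4a are formed and the same phenol 10 should result. This avoids both the 4-substituted cyclobutenone and the low-boiling alkyne.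

Step 9. Cleavage of the second, non-chelated ethoxy group may stall. Alternatively, acid released during the quench may drive cyclization of the prenyl group onto the freed C7 oxygen or hydrohalogenation of an alkene. The fallback sets out from ketone 21 and comes back at target 23. Excess NaSEt in DMF at 120–130 °C should remove both ethyl groups by SN2 attack of thiolate at the ethyl carbons under purely basic conditions, in which neither alkene can be protonated. The activated aryl silyl ether should be cleaved in the same pot, so compound 22 and step 10 are bypassed and no new compound is made (F0).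

Step 7. Deprotonation may compete at the benzylic-allylic CH2 of the prenyl group or on the pyran ring, or lithiation at the hindered C6 may remain incomplete. The fallback sets out from chromene 16 and comes back at carbinol 20, with the polarity of the bond formation reversed. Vilsmeier–Haack formylation (POCl3, DMF, 0 °C → rt, then water) should attack C6, the only unsubstituted position of the very electron-rich ring A, to give 5,7-diethoxy-2,2-dimethyl-8-(3-methylbut-2-en-1-yl)-2H-chromene-6-carbaldehyde F3. Addition of [4-(triisopropylsilyloxy)phenyl]magnesium bromide F4, made from purchased (4-bromophenoxy)triisopropylsilane and Mg in THF, then gives 20.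

Further compounds
F1 | step 3 | lithium ethoxyacetylide | [Li]C#COCC
F2 | step 3 | 1-ethoxy-5-methylhex-4-en-1-yne | CCOC#CCC=C(C)C
F0 | step 9 | none | none
F3 | step 7 | 5,7-diethoxy-2,2-dimethyl-8-(3-methylbut-2-en-1-yl)-2H-chromene-6-carbaldehyde | CCOc1c(C=O)c(OCC)c2C=CC(C)(C)Oc2c1CC=C(C)C
F4 | step 7 | [4-(triisopropylsilyloxy)phenyl]magnesium bromide | CC(C)[Si](Oc1ccc([Mg]Br)cc1)(C(C)C)C(C)C
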